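**Retrosynthetic overview**
- The diaryl ether is not made by Ullmann or SNAr coupling of two finished arenes: ring B (the resorcylic acid ring) is grown de novo on the ether oxygen.
- Target ⇒ (BBr3 dealkylation) methyl-ether/benzyl-ester precursor ⇒ (dehydrogenative aromatisation) 5-aryloxy-cyclohexane-1,3-dione ester ⇒ (malonate Michael–Dieckmann) α-aryloxy enone + dibenzyl malonate.
- α-Aryloxy enone ⇒ (Horner–Wadsworth–Emmons with hexanal) α-aryloxy ketophosphonate ⇒ (Rh-carbenoid O–H insertion) 8-hydroxyisocoumarin + diazo ketophosphonate, so the ether C–O bond is made to an sp3 carbon.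
- 8-Hydroxy-6-methoxy-3-pentylisocoumarin ⇒ (peri-selective demethylation, enol-lactonisation, lateral lithiation/acylation) methyl 2,4-dimethoxy-6-methylbenzoate + hexanoyl Weinreb amide.
- Ring order: ring A is bought aromatic, its pyranone ring is closed first, ring B is built last.

Assumption: the target has no stereocentre and no stereogenic double bond, so "single enantiomer" means the one achiral compound drawn; stereocentres in intermediates are transient, uncontrolled and erased before the end.

**Step 1**
Reactants: 1 methyl 2,4-dimethoxy-6-methylbenzoate; 2 N-methoxy-N-methylhexanamide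
Product: 4 methyl 2,4-dimethoxy-6-(2-oxoheptyl)benzoate, via benzylic organolithium 3 (not isolated)
Conditions: LiN(i-Pr)2 (1.2 equiv, commercial solution), THF, –78 °C; then 2 (1.3 equiv), –78 → 0 °C; 1 M HCl work-up
Reagents that add atoms: LiN(i-Pr)2 (lithium diisopropylamide), [Li+].CC(C)[N-]C(C)C
Why: Lateral (benzylic) lithiation of an ortho-toluate, whose two ortho substituents suppress self-condensation, places lithium on the benzylic carbon of 3, and Weinreb-amide acylation follows, in which the chelated tetrahedral adduct releases the ketone only on work-up so that no over-addition occurs.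

**Step 2**
Reactants: 4 methyl 2,4-dimethoxy-6-(2-oxoheptyl)benzoate
Product: 5 6,8-dimethoxy-3-pentyl-1H-isochromen-1-one
Conditions: TsOH·H2O (10 mol %), toluene, 110 °C, Dean–Stark
Reagents that add atoms: none
Why: Acid-catalysed enol-lactonisation (intramolecular transesterification), in which the benzylic ketone enolises into conjugation with the arene and the enol oxygen closes the six-membered ring onto the protonated ester while methanol is distilled out.

**Step 3**
Reactants: 5 6,8-dimethoxy-3-pentyl-1H-isochromen-1-one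
Product: 6 8-hydroxy-6-methoxy-3-pentyl-1H-isochromen-1-one
Conditions: BCl3 (1.5 equiv), CH2Cl2, –78 → 0 °C; H2O work-up
Reagents that add atoms: none
Why: Chelation-controlled Lewis-acid ether cleavage, in which BCl3 bridges the lactone carbonyl and the peri 8-methoxy oxygen so that chloride removes only that methyl group and the 6-methoxy group stays.

**Step 4**
Reactants: 6 8-hydroxy-6-methoxy-3-pentyl-1H-isochromen-1-one; 7 dimethyl (1-diazo-2-oxopropyl)phosphonate
Product: 8 dimethyl {1-[(6-methoxy-1-oxo-3-pentyl-1H-isochromen-8-yl)oxy]-2-oxopropyl}phosphonate (racemic)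
Conditions: Rh2(OAc)4 (2 mol %), 7 (1.5 equiv, slow addition), toluene, 80 °C
Reagents that add atoms: none
Why: Rh-carbenoid O–H insertion, in which the electrophilic divalent-rhodium carbenoid is captured by the phenol oxygen (oxonium ylide, then proton shift) faster than it cyclopropanates the enol-lactone alkene, so the ether bond is formed with no aryl halide and the new stereocentre is racemic and later destroyed.

**Step 5**
Reactants: 8 dimethyl {1-[(6-methoxy-1-oxo-3-pentyl-1H-isochromen-8-yl)oxy]-2-oxopropyl}phosphonate; 9 hexanal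
Product: 10 6-methoxy-8-{[(3Z)-2-oxonon-3-en-3-yl]oxy}-3-pentyl-1H-isochromen-1-one
Conditions: NaH (1.0 equiv), THF, 0 °C; then 9 (1.3 equiv), 0 → 20 °C
Reagents that add atoms: none
Why: Horner–Wadsworth–Emmons olefination of the stabilised ketophosphonate anion with an aliphatic aldehyde, which places the acyl group trans to the pentyl chain (mainly Z), the geometry being irrelevant because both alkene carbons become ring carbons.

**Step 6**
Reactants: 10 6-methoxy-8-{[(3Z)-2-oxonon-3-en-3-yl]oxy}-3-pentyl-1H-isochromen-1-one; 11 dibenzyl malonate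
Product: 13 benzyl 2-hydroxy-5-[(6-methoxy-1-oxo-3-pentyl-1H-isochromen-8-yl)oxy]-4-oxo-6-pentylcyclohex-2-ene-1-carboxylate (diastereomer mixture), via Michael adduct 12 (not isolated)
Conditions: NaH (1.1 equiv), 11 (1.1 equiv), THF, 0 °C; then 10, 20 → 65 °C; 1 M HCl work-up
Reagents that add atoms: none
Why: Proposed new method: this extends the malonate Michael–Dieckmann annulation known for dihydro-olivetolates to an α-aryloxy enone, where the malonate anion adds to the β-carbon (the aryloxy oxygen is only a weak donor because it is conjugated to the carbonyl-bearing ring A), the enolate is quenched by the malonate C–H, and the only six-membered Claisen closure available (methyl-ketone enolate onto a benzyl ester) is driven by deprotonation of the acidic 1,3-dione by the expelled benzyloxide, which also removes that alkoxide before it can open the lactone; the three new stereocentres are uncontrolled and all are erased in step 7.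

**Step 7**
Reactants: 13 benzyl 2-hydroxy-5-[(6-methoxy-1-oxo-3-pentyl-1H-isochromen-8-yl)oxy]-4-oxo-6-pentylcyclohex-2-ene-1-carboxylate
Product: 15 benzyl 4,6-dihydroxy-3-[(6-methoxy-1-oxo-3-pentyl-1H-isochromen-8-yl)oxy]-2-pentylbenzoate, via bromodione 14 (not isolated)
Conditions: Br2 (1.0 equiv), DMF, 0 °C, 1 h; then 80 °C
Reagents that add atoms: bromine, BrBr
Why: Bromination–dehydrobromination aromatisation as used for alkyl dihydro-resorcylates, in which the dione enol is brominated at C3 (giving 14) much faster than either arene or the lactone alkene and HBr is then lost on warming (1,4-elimination through the enol with removal of the C6 hydrogen, or after relay of bromine to C1), the resulting cyclohexadienone enolising to the resorcinol, while the aryloxy group stays because the only hydrogen β to the C5–O bond is not acidified by either carbonyl.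

**Step 8**
Reactants: 15 benzyl 4,6-dihydroxy-3-[(6-methoxy-1-oxo-3-pentyl-1H-isochromen-8-yl)oxy]-2-pentylbenzoate
Product: 16 4,6-dihydroxy-3-[(6-hydroxy-1-oxo-3-pentyl-1H-isochromen-8-yl)oxy]-2-pentylbenzoic acid (CNP0439913.0)
Conditions: BBr3 (6 equiv), CH2Cl2, –78 → 20 °C; then ice/H2O
Reagents that add atoms: none
Why: Lewis-acid dealkylation, in which BBr3 cleaves the 6-methyl ether and the benzyl ester by bromide attack on the boron-activated oxygens in one operation, the free phenols being masked as aryl borates that deactivate the rings towards C-benzylation, while the diaryl ether, enol lactone and resorcylic acid survive at or below room temperature.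

**Compound list**
1 | methyl 2,4-dimethoxy-6-methylbenzoate | COC(=O)c1c(C)cc(OC)cc1OC | starting material
2 | N-methoxy-N-methylhexanamide | CCCCCC(=O)N(C)OC | starting material
3 | methyl 2-(lithiomethyl)-4,6-dimethoxybenzoate | COC(=O)c1c(C[Li])cc(OC)cc1OC | intermediate
4 | methyl 2,4-dimethoxy-6-(2-oxoheptyl)benzoate | COC(=O)c1c(CC(=O)CCCCC)cc(OC)cc1OC | intermediate
5 | 6,8-dimethoxy-3-pentyl-1H-isochromen-1-one | CCCCCc1cc2cc(OC)cc(OC)c2c(=O)o1 | intermediate
6 | 8-hydroxy-6-methoxy-3-pentyl-1H-isochromen-1-one | CCCCCc1cc2cc(OC)cc(O)c2c(=O)o1 | intermediate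
7 | dimethyl (1-diazo-2-oxopropyl)phosphonate | COP(=O)(OC)C(=[N+]=[N-])C(C)=O | starting material
8 | dimethyl {1-[(6-methoxy-1-oxo-3-pentyl-1H-isochromen-8-yl)oxy]-2-oxopropyl}phosphonate, racemic | CCCCCc1cc2cc(OC)cc(OC(C(C)=O)P(=O)(OC)OC)c2c(=O)o1 | intermediate
9 | hexanal | CCCCCC=O | starting material
10 | 6-methoxy-8-{[(3Z)-2-oxonon-3-en-3-yl]oxy}-3-pentyl-1H-isochromen-1-one | CCCCC/C=C(\Oc1cc(OC)cc2cc(CCCCC)oc(=O)c12)C(C)=O | intermediate
11 | dibenzyl malonate | O=C(CC(=O)OCc1ccccc1)OCc1ccccc1 | starting material
12 | dibenzyl 2-{3-[(6-methoxy-1-oxo-3-pentyl-1H-isochromen-8-yl)oxy]-2-oxononan-4-yl}propanedioate, racemic diastereomer mixture | CCCCCC(C(Oc1cc(OC)cc2cc(CCCCC)oc(=O)c12)C(C)=O)C(C(=O)OCc1ccccc1)C(=O)OCc1ccccc1 | intermediate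
13 | benzyl 2-hydroxy-5-[(6-methoxy-1-oxo-3-pentyl-1H-isochromen-8-yl)oxy]-4-oxo-6-pentylcyclohex-2-ene-1-carboxylate, racemic diastereomer mixture | CCCCCC1C(C(=O)OCc2ccccc2)C(O)=CC(=O)C1Oc1cc(OC)cc2cc(CCCCC)oc(=O)c12 | intermediate
14 | benzyl 3-bromo-2-hydroxy-5-[(6-methoxy-1-oxo-3-pentyl-1H-isochromen-8-yl)oxy]-4-oxo-6-pentylcyclohex-2-ene-1-carboxylate, racemic diastereomer mixture | CCCCCC1C(C(=O)OCc2ccccc2)C(O)=C(Br)C(=O)C1Oc1cc(OC)cc2cc(CCCCC)oc(=O)c12 | intermediate
15 | benzyl 4,6-dihydroxy-3-[(6-methoxy-1-oxo-3-pentyl-1H-isochromen-8-yl)oxy]-2-pentylbenzoate | CCCCCc1c(Oc2cc(OC)cc3cc(CCCCC)oc(=O)c23)c(O)cc(O)c1C(=O)OCc1ccccc1 | intermediate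
16 | 4,6-dihydroxy-3-[(6-hydroxy-1-oxo-3-pentyl-1H-isochromen-8-yl)oxy]-2-pentylbenzoic acid | CCCCCc1cc2cc(O)cc(Oc3c(O)cc(O)c(C(=O)O)c3CCCCC)c2c(=O)o1 | target

**Totals and risks**
Total step count: 8. Longest linear sequence: 8 steps (1 → 16, fully linear).

Most likely to fail: step 6 (the greatest risk), step 7 and step 4. The fallbacks follow in step order.

Step 4 (O–H insertion into a chelated, hindered peri-hydroxyl). Insertion may be slow, leaving carbenoid dimerisation or cyclopropanation of the lactone alkene to compete. The fallback makes the same ether bond by epoxide opening and sets out from 6. Commercial (E)-non-3-en-2-one is epoxidised (H2O2, NaOH, MeOH, 0 °C, Weitz–Scheffer) to racemic trans-3,4-epoxynonan-2-one F1. Heating 6 with F1 and Cs2CO3 (or catalytic KH) in DMF at 60 °C opens the epoxide at the carbon next to the carbonyl, with inversion there, to give racemic (3S,4S)-4-hydroxy-3-[(6-methoxy-1-oxo-3-pentyl-1H-isochromen-8-yl)oxy]nonan-2-one F2. F2 dehydrates in the same pot (E1cB), and the route is rejoined at 10, bypassing steps 4 and 5.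

Step 6 (Michael–Dieckmann on the α-aryloxy enone). The captodative, β-alkyl enone may be too poor an acceptor for malonate, and the ketone enolate beside the ether oxygen could attack the peri lactone carbonyl, although that closure would give a non-enolisable quaternary diketone and should be reversible. The fallback swaps donor and acceptor and sets out from 6. Phenol 6 is O-alkylated with chloroacetone (K2CO3, acetone, 56 °C) to 6-methoxy-8-(2-oxopropoxy)-3-pentyl-1H-isochromen-1-one F3. Separately, 9 and 11 are condensed (piperidine/AcOH, toluene, Dean–Stark, Knoevenagel) to dibenzyl 2-hexylidenemalonate F4. Pyrrolidine (20 mol %) with PhCO2H in CHCl3 at 20 °C then adds F3, through its more substituted oxygen-bearing enamine, to the doubly activated alkene of F4. This gives the same Michael adduct, so the route is rejoined at 12, which is closed to 13 with NaH in THF as before.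

Step 7 (Br2 aromatisation). Bromine transfer to C5/C7 of ring A, to C4 of the isocoumarin or to the new resorcinol ring may compete with loss of HBr. The fallback is halogen-free and sets out from 13. Me3SiOTf (2.5 equiv) and Et3N in CH2Cl2 at 0 °C give benzyl 5-[(6-methoxy-1-oxo-3-pentyl-1H-isochromen-8-yl)oxy]-6-pentyl-2,4-bis(trimethylsilyloxy)cyclohexa-1,3-diene-1-carboxylate F5. DDQ (1.1 equiv, benzene, 20 °C) abstracts hydride from the aryloxy-bearing C5 and the cation loses the C6 proton to give benzyl 3-[(6-methoxy-1-oxo-3-pentyl-1H-isochromen-8-yl)oxy]-2-pentyl-4,6-bis(trimethylsilyloxy)benzoate F6. Dilute HCl in MeOH desilylates F6, and the route is rejoined at 15.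

**Further compounds**
F1 | step 4 | rac-(3R,4S)-3,4-epoxynonan-2-one (trans) | CC(=O)[C@@H]1O[C@H]1CCCCC
F2 | step 4 | rac-(3S,4S)-4-hydroxy-3-[(6-methoxy-1-oxo-3-pentyl-1H-isochromen-8-yl)oxy]nonan-2-one | CC(=O)[C@@H](Oc1cc(OC)cc2cc(CCCCC)oc(=O)c12)[C@@H](O)CCCCC
F3 | step 6 | 6-methoxy-8-(2-oxopropoxy)-3-pentyl-1H-isochromen-1-one | CCCCCc1cc2cc(OC)cc(OCC(C)=O)c2c(=O)o1
F4 | step 6 | dibenzyl 2-hexylidenemalonate | CCCCCC=C(C(=O)OCc1ccccc1)C(=O)OCc1ccccc1
F5 | step 7 | benzyl 5-[(6-methoxy-1-oxo-3-pentyl-1H-isochromen-8-yl)oxy]-6-pentyl-2,4-bis(trimethylsilyloxy)cyclohexa-1,3-diene-1-carboxylate, racemic diastereomer mixture | CCCCCC1C(Oc2cc(OC)cc3cc(CCCCC)oc(=O)c23)C(O[Si](C)(C)C)=CC(O[Si](C)(C)C)=C1C(=O)OCc1ccccc1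
F6 | step 7 | benzyl 3-[(6-methoxy-1-oxo-3-pentyl-1H-isochromen-8-yl)oxy]-2-pentyl-4,6-bis(trimethylsilyloxy)benzoate | CCCCCc1c(Oc2cc(OC)cc3cc(CCCCC)oc(=O)c23)c(O[Si](C)(C)C)cc(O[Si](C)(C)C)c1C(=O)OCc1ccccc1
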